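**Retrosynthetic overview**

1. Target (chamigrane locants: ring B = C1–C5, spiro C6, ring A = C7–C11) ⇒ C3–Cl by bromine-assisted substitution of a C3 carbinol; C3–Me by methyl addition to a C3 ketone; C2–Br by α-bromination after diastereotopos-selective enolisation of a ring B cyclohexanone; C7–Me by methylation of an enol triflate.
2. ⇒ a spiro[5.5]undeca-1,4-diene-3,7-dione that already carries the C10 bromide; ring A, the C6–C11 bond between two quaternary carbons and the dearomatised ring B all arise in one oxidative semipinacol ring expansion of a 4-(1-hydroxycyclopentyl)phenol (cyclopentane → cyclohexanone).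
3. Enabling feature: the tertiary carbinol carbon of the cyclopentane (future C7) is bonded to the para carbon of a phenol (future C6), and its ring neighbour is the quaternary CMe2 carbon (future C11); oxidation of the phenol makes C6 electrophilic and the C7–C11 bond migrates to it while C7 becomes a ketone.
4. ⇒ aryl Grignard addition to (R)-3-bromo-2,2-dimethylcyclopentanone, made from 2,2-dimethylcyclopentane-1,3-dione by CBS reduction and Appel inversion.
5. Ring order: the cyclopentane is purchased; ring A (six-membered) is made from it by ring expansion in the same step that turns the benzene ring into the ring B dienone; ring B is then saturated and halogenated.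

Key step: step 4

Assumption: the target is (2S,3S,6S,10R) in chamigrane locants, which are used in all spiro names below; compounds 1 and 4 are taken as purchasable.

**Route**

Step 1
Reactants: 1 2,2-dimethylcyclopentane-1,3-dione
Product: 2 (S)-3-hydroxy-2,2-dimethylcyclopentan-1-one
Conditions: (R)-2-methyl-CBS-oxazaborolidine (10 mol %), BH3·SMe2 (0.6 equiv), THF, −30 °C; MeOH quench
Reagents that add atoms: none
Why: Corey–Bakshi–Shibata reduction desymmetrises the diketone, the borane-bound carbonyl taking the quaternary C2 as its large group so that hydride should enter the face that gives the (S)-carbinol, and the limited borane stops the reduction at the hydroxy ketone.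

Step 2
Reactants: 2 (S)-3-hydroxy-2,2-dimethylcyclopentan-1-one
Product: 3 (R)-3-bromo-2,2-dimethylcyclopentan-1-one
Conditions: PPh3, CBr4, CH2Cl2, 0 → 40 °C
Reagents that add atoms: tetrabromomethane, BrC(Br)(Br)Br
Why: Appel reaction, in which bromide displaces the alkoxyphosphonium group by SN2 with inversion (S → R); the five-membered ring tolerates backside attack next to the quaternary carbon and the β-carbonyl group disfavours ionisation and methyl shift.

Step 3
Reactants: 3 (R)-3-bromo-2,2-dimethylcyclopentan-1-one; 4 (4-bromophenoxy)trimethylsilane
Product: 7 4-[(1R,3R)-3-bromo-1-hydroxy-2,2-dimethylcyclopentyl]phenol, via aryl Grignard reagent 5 (not isolated), via bromomagnesium alkoxide 6 (not isolated)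
Conditions: 4, Mg, THF, 50 °C; then CeCl3, 3, THF, −78 → 0 °C; then MeOH, K2CO3 (cat.), 0 °C
Reagents that add atoms: none
Why: Grignard 1,2-addition to the hindered ketone, kept non-basic by CeCl3 so that enolisation is suppressed, should place the aryl group trans to bromine (the C1 epimer would serve equally, since C1 becomes the C7 carbonyl carbon), and mild methanolysis frees the phenol from its trimethylsilyl ether.

Step 4
Reactants: 7 4-[(1R,3R)-3-bromo-1-hydroxy-2,2-dimethylcyclopentyl]phenol
Product: 8 (10R)-10-bromo-11,11-dimethylspiro[5.5]undeca-1,4-diene-3,7-dione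
Conditions: PhI(OAc)2 (1.1 equiv), (CF3)2CHOH, 0 °C
Reagents that add atoms: none
Why: Two-electron oxidation of the phenol by PhI(OAc)2 in the ionising, non-nucleophilic solvent makes the para carbon C6 of ring B electrophilic (phenoxenium character), and the lone pair of the C7 hydroxyl then drives a semipinacol 1,2-shift of the C7–C11 bond onto C6, which expands the cyclopentane to the six-membered ring A, joins the two quaternary carbons C6 and C11, turns C7 into a ketone and leaves ring B as a 2,5-cyclohexadienone. The closest known reaction type is the hypervalent-iodine oxidative dearomatisation of 4-(1-hydroxyalkyl)phenols with 1,2-alkyl shift (oxidative semipinacol or Wagner–Meerwein transposition), ring-expanding cases included. Ring A is formed by ring expansion through a suprafacial 1,2-alkyl migration and not by a cyclisation, and ring B is not closed but dearomatised. No new stereocentre is formed, because the two enone arms on C6 are constitutionally identical, and C10 is carried through unchanged. The step needs migration of the quaternary C11 and not of the methylene C8, which the higher migratory aptitude of the more substituted carbon should secure even with bromine on C10, and it needs the cation not to be trapped, which the non-nucleophilic solvent secures.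

Step 5
Reactants: 8 (10R)-10-bromo-11,11-dimethylspiro[5.5]undeca-1,4-diene-3,7-dione
Product: 9 (10R)-10-bromo-11,11-dimethyl-3-oxospiro[5.5]undeca-1,4,7-trien-7-yl trifluoromethanesulfonate
Conditions: KN(SiMe3)2, THF, −78 °C; then PhNTf2, −78 → 0 °C
Reagents that add atoms: N-phenylbis(trifluoromethanesulfonimide), O=S(=O)(N(c1ccccc1)S(=O)(=O)C(F)(F)F)C(F)(F)F
Why: Enol triflate formation can only occur toward C8, because C6 is quaternary and the cross-conjugated dienone of ring B has no sp3 α-hydrogen, while displacement of the C10 bromide by the enolate carbon is geometrically disfavoured inside the six-membered ring at −78 °C.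

Step 6
Reactants: 9 (10R)-10-bromo-11,11-dimethyl-3-oxospiro[5.5]undeca-1,4,7-trien-7-yl trifluoromethanesulfonate
Product: 10 (10R)-10-bromo-7,11,11-trimethylspiro[5.5]undeca-1,4,7-trien-3-one
Conditions: Me2Zn, Pd(PPh3)4 (5 mol %), THF, 0 °C → rt
Reagents that add atoms: dimethylzinc, C[Zn]C
Why: Negishi coupling of the enol triflate installs the C7 methyl group with the C7=C8 double bond fixed in place, since dimethylzinc does not add to the dienone without a Lewis acid and zerovalent palladium does not insert into the secondary alkyl bromide under these conditions.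

Step 7
Reactants: 10 (10R)-10-bromo-7,11,11-trimethylspiro[5.5]undeca-1,4,7-trien-3-one
Product: 11 (10R)-10-bromo-7,11,11-trimethylspiro[5.5]undec-7-en-3-one
Conditions: H2 (1 atm), Pd/C, EtOAc, rt
Reagents that add atoms: none
Why: Heterogeneous catalytic hydrogenation should saturate the two disubstituted enone double bonds of ring B and leave the trisubstituted C7=C8 bond next to the quaternary C6 and the alkyl bromide untouched; C6 is still not a stereocentre.

Step 8
Reactants: 11 (10R)-10-bromo-7,11,11-trimethylspiro[5.5]undec-7-en-3-one
Product: 12 {[(6S,10R)-10-bromo-7,11,11-trimethylspiro[5.5]undeca-2,7-dien-3-yl]oxy}trimethylsilane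
Conditions: (R,R)-bis(1-phenylethyl)amine, n-BuLi, THF, −78 °C; then Me3SiCl (internal quench), 11, −100 → −78 °C
Reagents that add atoms: chlorotrimethylsilane, C[Si](C)(C)Cl
Why: Diastereotopos-selective deprotonation by a twofold-symmetric chiral lithium amide with in situ silylation distinguishes the two α-methylene groups of the ring B ketone and so makes C6 a stereocentre under reagent control; by analogy with 4-substituted cyclohexanones (ring B chair with C11 equatorial and C7 axial) the (R,R)-amide should enolise toward the methylene that becomes C2, which fixes C6 as (S).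

Step 9
Reactants: 12 {[(6S,10R)-10-bromo-7,11,11-trimethylspiro[5.5]undeca-2,7-dien-3-yl]oxy}trimethylsilane
Product: 13 (2S,6S,10R)-2,10-dibromo-7,11,11-trimethylspiro[5.5]undec-7-en-3-one
Conditions: N-bromosuccinimide, THF, −78 → 0 °C
Reagents that add atoms: N-bromosuccinimide, O=C1CCC(=O)N1Br
Why: Electrophilic α-bromination of the silyl enol ether places bromine regiospecifically at C2 on the face of ring B away from the axial C7 substituent, which gives the equatorial bromide cis to C11, and this is also the thermodynamically preferred epimer of the enolisable centre.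

Step 10
Reactants: 13 (2S,6S,10R)-2,10-dibromo-7,11,11-trimethylspiro[5.5]undec-7-en-3-one
Product: 14 (2S,3R,6S,10R)-2,10-dibromo-3,7,11,11-tetramethylspiro[5.5]undec-7-en-3-ol
Conditions: MeMgBr, CeCl3, THF, −78 °C; aq. NH4Cl at −78 °C
Reagents that add atoms: methylmagnesium bromide, C[Mg]Br
Why: Organocerium-type 1,2-addition to the α-bromo ketone, non-basic enough to avoid enolisation and halogen–metal exchange, should give the tertiary carbinol mainly by attack trans to bromine, and either C3 epimer is usable because C3 is ionised in the next step.

Step 11
Reactants: 14 (2S,3R,6S,10R)-2,10-dibromo-3,7,11,11-tetramethylspiro[5.5]undec-7-en-3-ol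
Product: 15 (2S,3S,6S,10R)-2,10-dibromo-3-chloro-3,7,11,11-tetramethylspiro[5.5]undec-7-ene
Conditions: HCl (g), CH2Cl2, −20 → 0 °C
Reagents that add atoms: hydrogen chloride, Cl
Why: SN1 substitution with neighbouring-group participation, in which loss of water from C3 gives a cation bridged by the C2 bromine on its own face (bromonium ion) and chloride opens it at the tertiary carbon C3 from the opposite face, so that chlorine should end trans to bromine and cis to C7 (3S) with the methyl group axial.

**Compound list**

1 | 2,2-dimethylcyclopentane-1,3-dione | CC1(C)C(=O)CCC1=O | starting material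
2 | (S)-3-hydroxy-2,2-dimethylcyclopentan-1-one | O=C1CC[C@H](O)C1(C)C | intermediate
3 | (R)-3-bromo-2,2-dimethylcyclopentan-1-one | O=C1CC[C@@H](Br)C1(C)C | intermediate
4 | (4-bromophenoxy)trimethylsilane | C[Si](C)(C)Oc1ccc(Br)cc1 | starting material
5 | [4-(trimethylsilyloxy)phenyl]magnesium bromide | C[Si](C)(C)Oc1ccc([Mg]Br)cc1 | intermediate (not isolated)
6 | bromomagnesium (1R,3R)-3-bromo-2,2-dimethyl-1-[4-(trimethylsilyloxy)phenyl]cyclopentan-1-olate | C[Si](C)(C)Oc1ccc(cc1)[C@]1(O[Mg]Br)CC[C@@H](Br)C1(C)C | intermediate (not isolated)
7 | 4-[(1R,3R)-3-bromo-1-hydroxy-2,2-dimethylcyclopentyl]phenol (aryl trans to Br; the C1 epimer converges) | Oc1ccc(cc1)[C@]1(O)CC[C@@H](Br)C1(C)C | intermediate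
8 | (10R)-10-bromo-11,11-dimethylspiro[5.5]undeca-1,4-diene-3,7-dione | O=C1CC[C@@H](Br)C(C)(C)C12C=CC(=O)C=C2 | intermediate
9 | (10R)-10-bromo-11,11-dimethyl-3-oxospiro[5.5]undeca-1,4,7-trien-7-yl trifluoromethanesulfonate | O=C1C=CC2(C=C1)C(OS(=O)(=O)C(F)(F)F)=CC[C@@H](Br)C2(C)C | intermediate
10 | (10R)-10-bromo-7,11,11-trimethylspiro[5.5]undeca-1,4,7-trien-3-one | O=C1C=CC2(C=C1)C(C)=CC[C@@H](Br)C2(C)C | intermediate
11 | (10R)-10-bromo-7,11,11-trimethylspiro[5.5]undec-7-en-3-one | O=C1CCC2(CC1)C(C)=CC[C@@H](Br)C2(C)C | intermediate
12 | {[(6S,10R)-10-bromo-7,11,11-trimethylspiro[5.5]undeca-2,7-dien-3-yl]oxy}trimethylsilane | CC1=CC[C@@H](Br)C(C)(C)[C@]12CCC(O[Si](C)(C)C)=CC2 | intermediate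
13 | (2S,6S,10R)-2,10-dibromo-7,11,11-trimethylspiro[5.5]undec-7-en-3-one | CC1=CC[C@@H](Br)C(C)(C)[C@]12CCC(=O)[C@@H](Br)C2 | intermediate
14 | (2S,3R,6S,10R)-2,10-dibromo-3,7,11,11-tetramethylspiro[5.5]undec-7-en-3-ol (major C3 epimer; the other converges) | CC1=CC[C@@H](Br)C(C)(C)[C@]12CC[C@@](C)(O)[C@@H](Br)C2 | intermediate
15 | (2S,3S,6S,10R)-2,10-dibromo-3-chloro-3,7,11,11-tetramethylspiro[5.5]undec-7-ene | CC1=CC[C@@H](Br)C(C)(C)[C@]12CC[C@](C)(Cl)[C@@H](Br)C2 | target

**Step count and risks**

Total step count: 11. Longest linear sequence: 11 steps (1 → 15; the aryl partner 4 is purchased).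

Steps most likely to fail:

- **Step 11.** The C3 cation may be captured without bromine bridging, which loses the anti relationship. The bromonium ion may open at C2 with shift of bromine to C3. A proton may be lost (E1), or HCl may add to the ring A double bond. The fallback replaces substitution at a carbinol by anti addition to an alkene and sets out from 12. Methyllithium cleaves the silyl enol ether to the lithium enolate, which PhNTf2 converts into (6S,10R)-10-bromo-7,11,11-trimethylspiro[5.5]undeca-2,7-dien-3-yl trifluoromethanesulfonate F1. Negishi methylation (Me2Zn, Pd(PPh3)4) gives (6S,10R)-10-bromo-3,7,11,11-tetramethylspiro[5.5]undeca-2,7-diene F2. Bromochlorination of the less hindered ring B double bond with Bu4NBrCl2 in CH2Cl2 at −78 °C (bromonium ion on the face away from the axial C7, chloride at the tertiary C3) comes back to the route at 15.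

- **Step 2.** Displacement at the carbinol next to the quaternary carbon may be slow, and elimination toward C4 may compete. The fallback uses a discrete sulfonate and free bromide in place of phosphonium activation and sets out from 2. Tf2O and pyridine in CH2Cl2 at −20 °C give (S)-2,2-dimethyl-3-oxocyclopentyl trifluoromethanesulfonate F3. LiBr in acetone displaces it with inversion and comes back to the route at 3.

- **Step 8.** Discrimination of the two α-methylene groups may be weak or reversed, because the axial α-hydrogens lie under the axial C7 substituent and the analogy with simple 4-substituted cyclohexanones may not hold. The fallback uses enamine catalysis in place of a lithium amide and sets out from 11. Diastereoselective organocatalytic α-bromination (chiral 4,5-diphenylimidazolidine, benzoic acid, 4,4-dibromo-2,6-di-tert-butylcyclohexa-2,5-dienone as bromine donor, THF, −30 °C) comes back to the route at 13, and the bromide can settle into the equatorial position by enolisation. No new compound arises (F0).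

Further compounds
F1 | step 11 | (6S,10R)-10-bromo-7,11,11-trimethylspiro[5.5]undeca-2,7-dien-3-yl trifluoromethanesulfonate | CC1=CC[C@@H](Br)C(C)(C)[C@]12CCC(OS(=O)(=O)C(F)(F)F)=CC2
F2 | step 11 | (6S,10R)-10-bromo-3,7,11,11-tetramethylspiro[5.5]undeca-2,7-diene | CC1=CC[C@@H](Br)C(C)(C)[C@]12CCC(C)=CC2
F3 | step 2 | (S)-2,2-dimethyl-3-oxocyclopentyl trifluoromethanesulfonate | O=C1CC[C@H](OS(=O)(=O)C(F)(F)F)C1(C)C
F0 | step 8 | none | none
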